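The earlier runs and the new flask are simulated from invented constants; scatter was added.

Take the amounts first: Saturday's flask holds free monomer and initiator at 100 to one, and the readings reach to 120 s.

- Saturday's: free monomer 41 mM; initiator 0.41 mM; the very flask that is asked about, followed so far
- flask: free monomer 41 mM; initiator 0.41 mM; time 25 min

Saturday's run (percent of the free monomer charged)

| time / s | monomer in chains / % | free monomer / % |
|---|---|---|
| 10.0 | 0 | 99 |
| 25.0 | 1 | 99 |
| 40.0 | 1 | 97 |
| 60.0 | 8 | 88 |
| 90.0 | 14 | 86 |
| 120 | 28 | 77 |

(scatter of a reading: 2 percentage points)

- amount of monomer in chains in percent of the free monomer charged, at 2.5 min, 8.0 min and 25 min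

- the numbers in the tables scatter by 2 percentage points (one standard deviation)

Count monomer in chains as the charge minus free monomer. What law does the loss follow? From 40.0 s to 120 s the time grows by 3.00, its square by 9.00, and the loss as read, scatter included, by 7.67. Read this as slow initiation with living ends accumulating steadily, so that ln(charge/c(free monomer)) grows with the square of time.

Name the time at which that logarithm reaches one the build-up time. The last free-monomer reading gives 235 s. Does it fit the earlier readings? At 90.0 s it predicts free monomer of 86.4%, and the reading is 86%; at 60.0 s it predicts 93.7% against a reading of 88%, with a scatter of 2 percentage points.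

How far does it carry? My reckoning gives 33.5% in chains at 2.5 min, a time 1.25 times that of the last reading. At 8.0 min, 4.00 times that time, it gives 98.5%, and at 25 min it gives 100%. Both later values assume that the law continues past 120 s, where Saturday's readings stop.

The forecast, which differs from this reckoning, stands at 36%, 93% and 99%, saying “By 25 min it should be essentially complete”.

The flask gives 33.8%, 86.0% and 91.6%.

    free monomer + initiator → living end + monomer in chains (k = 0.0960 M⁻¹ s⁻¹)
    free monomer + living end → monomer in chains + living end, rate k2*[living end]*[free monomer] (k = 32.0 M⁻¹ s⁻¹)
    free monomer → decomposition product (k = 4.20 × 10⁻⁷ s⁻¹)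
    monomer in chains + living end → free monomer + living end, rate k4*[living end] as long as [monomer in chains] is above zero (k = 0.110 s⁻¹)

The first value checks the build-up time, but the later ones fall short of it. Free monomer stands at 8.37% at 25.0 min, and the build-up time puts that level at 6.17 min, yet at 6.25 min the flask has 78.9% in chains and at 12.5 min it has 91.0%. This level is the equilibrium monomer concentration: living ends return monomer in chains to free monomer, and the same flask run without that return ends at >99.9% in chains, against 91.6%.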